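**Plan**

1. Locants: ring A is C1 (carbinol carbon), C2 (lactone α‑CH), C3 (ring‑fusion CH), C4 (CH‑iPr), C5, C6; ring B is C2–C(=O)–O–CH2–C(CO2H)=C7H–C3; the acyl half is a C1′–C6′ cyclohexene carrying a Cβ=Cα side chain.
2. Cuts: the ester C–O at the C1 CH2O group; the C1 diol back to C1=CH2 and a C1 ketone; the lactone C=O back to an enol‑ether CH; the O–CH2 bond of ring B with re‑closure of C2–C7 ([3,3]); the cyclopropane to an enone plus an allylic sulfonium ylide; ring A to isovaleraldehyde and methyl vinyl ketone; in the acyl half both C–CH2OH bonds, Cα=Cβ and C1′–Cβ.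
3. Enabling feature: ring B, the seven‑membered lactone C2–C(=O)–O–CH2–C(CO2H)=C7H–C3 fused to ring A at C2–C3, is at the aldehyde level a 2,5‑dihydrooxepine. That is the [3,3] isomer of a cyclopropane C2–C3–C7 with a formyl group on C2 cis to a 1‑carboxyvinyl group on C7.
4. Forward order: ring A by aldol condensation, the cyclopropane by ylide addition, ring B by retro‑Claisen ring expansion, then oxidation to the β‑keto lactone, C1 methylenation and dihydroxylation. The acyl half is built from ent‑cryptone (vinyl cuprate/triflation, Wittig, twofold Stille hydroxymethylation) and joined by esterification before acidolysis.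
5. Stereochemistry: C4 from the (R)‑prolinol‑ether Michael addition; C3 from ylide attack anti to isopropyl; C2 by equilibration to the trans‑fused, equatorial arrangement; C1 from equatorial osmylation; C1′/C6′ from the (S)‑catalyst and anti cuprate addition; the E enoate from a stabilised‑ylide Wittig reaction and stereoretentive coupling.

Key step: step 7

Assumption: catalyst sense follows the usual steric‑shielding model of diarylprolinol‑ether enamines, so the (R)‑catalyst should give (R)‑3 and the (S)‑catalyst (S)‑19; any minor enantiomer should end as a separable diastereomer after the union in step 20.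
Assumption: the C2 configuration of the target is taken to be the thermodynamically preferred one (trans ring fusion, lactone carbonyl equatorial), so it can be set by equilibration at the β‑keto lactone stage.

**Route**

Step 1
Reactants: 1 isovaleraldehyde (3‑methylbutanal); 2 methyl vinyl ketone (but‑3‑en‑2‑one)
Product: 3 (2R)‑5‑oxo‑2‑(propan‑2‑yl)hexanal
Conditions: (R)‑2‑[methoxy(diphenyl)methyl]pyrrolidine (5 mol %), ethyl 3,4‑dihydroxybenzoate (20 mol %), neat, 4 °C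
Reagents that add atoms: none
Why: Organocatalytic enamine Michael addition in which the (R)‑prolinol ether shields one face of the enamine of 1, so the enone should add to the other face and set the α‑carbon as R, with the catechol co‑catalyst activating the enone by hydrogen bonding.

Step 2
Reactants: 3 (2R)‑5‑oxo‑2‑(propan‑2‑yl)hexanal
Product: 4 (4R)‑4‑(propan‑2‑yl)cyclohex‑2‑en‑1‑one ((R)‑cryptone)
Conditions: LiOH (cat.), iPrOH, rt
Reagents that add atoms: none
Why: Intramolecular aldol condensation (6‑exo attack of the methyl ketone enolate on the aldehyde, then E1cB dehydration), in which ring closure should outrun α‑epimerisation under the mild conditions so the isopropyl stereocentre is carried into ring A.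

Step 3
Reactants: 4 (R)‑cryptone; 5 formaldehyde
Product: 6 (4R)‑2‑(hydroxymethyl)‑4‑(propan‑2‑yl)cyclohex‑2‑en‑1‑one
Conditions: 37 % aq. CH2O, DMAP (20 mol %), THF/H2O, rt
Reagents that add atoms: none
Why: Morita–Baylis–Hillman reaction, in which reversible conjugate addition of DMAP gives an enolate that is hydroxymethylated at C2 before the catalyst is expelled, leaving C4 untouched.

Step 4
Reactants: 6 (4R)‑2‑(hydroxymethyl)‑4‑(propan‑2‑yl)cyclohex‑2‑en‑1‑one
Product: 7 (4R)‑2‑({[tert‑butyl(dimethyl)silyl]oxy}methyl)‑4‑(propan‑2‑yl)cyclohex‑2‑en‑1‑one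
Conditions: TBSCl, imidazole, CH2Cl2, 0 °C → rt
Reagents that add atoms: tert‑butyl(chloro)dimethylsilane, CC(C)(C)[Si](C)(C)Cl
Why: Standard silylation of a primary alcohol, so that the hydroxymethyl group can neither be lost by retro‑aldol cleavage nor be alkylated under the basic ylide conditions of step 5.

Step 5
Reactants: 7 (4R)‑2‑({[tert‑butyl(dimethyl)silyl]oxy}methyl)‑4‑(propan‑2‑yl)cyclohex‑2‑en‑1‑one; 8 tert‑butyl 2‑(bromomethyl)prop‑2‑enoate
Product: 10 tert‑butyl 2‑[(1S,5R,6S,7S)‑1‑({[tert‑butyl(dimethyl)silyl]oxy}methyl)‑2‑oxo‑5‑(propan‑2‑yl)bicyclo[4.1.0]heptan‑7‑yl]prop‑2‑enoate, via sulfonium salt 9 (not isolated)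
Conditions: Me2S, Cs2CO3, MeCN, rt
Reagents that add atoms: none
Why: Michael‑initiated ring closure with an allylic sulfonium ylide (Corey–Chaykovsky‑type vinylcyclopropanation), in which the ylide carbon should add to the enone β‑carbon anti to the isopropyl group, the enolate displaces dimethyl sulfide on the same face, and the acrylate takes the exo position on C7, cis to the CH2OTBS group.

Step 6
Reactants: 10 tert‑butyl 2‑[(1S,5R,6S,7S)‑1‑({[tert‑butyl(dimethyl)silyl]oxy}methyl)‑2‑oxo‑5‑(propan‑2‑yl)bicyclo[4.1.0]heptan‑7‑yl]prop‑2‑enoate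
Product: 11 tert‑butyl 2‑[(1S,5R,6S,7S)‑1‑(hydroxymethyl)‑2‑oxo‑5‑(propan‑2‑yl)bicyclo[4.1.0]heptan‑7‑yl]prop‑2‑enoate
Conditions: HF·pyridine, THF, 0 °C → rt
Reagents that add atoms: none
Why: Fluoride cleavage of the primary silyl ether under mildly acidic conditions, which should spare the tert‑butyl ester, the acrylate and the base‑sensitive β‑hydroxy ketone (no retro‑aldol).

Step 7
Reactants: 11 tert‑butyl 2‑[(1S,5R,6S,7S)‑1‑(hydroxymethyl)‑2‑oxo‑5‑(propan‑2‑yl)bicyclo[4.1.0]heptan‑7‑yl]prop‑2‑enoate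
Product: 13 tert‑butyl (5aS,6R)‑9‑oxo‑6‑(propan‑2‑yl)‑3,5a,6,7,8,9‑hexahydro‑2‑benzoxepine‑4‑carboxylate, via cyclopropyl aldehyde 12 (not isolated)
Conditions: Dess–Martin periodinane, pyridine, CH2Cl2, 0 °C → rt; then PhH, 60 °C
Reagents that add atoms: none
Why: Dess–Martin oxidation frees the aldehyde 12, in which the formyl group on C1 and the exo 1‑(tert‑butoxycarbonyl)vinyl group on C7 are cis on the cyclopropane, and a concerted [3,3] hetero‑Cope (retro‑Claisen) shift through a boat‑like array then bonds the formyl oxygen to the vinyl CH2, breaks the C1–C7 bond and shifts both π bonds. The closest known reaction is the retro‑Claisen rearrangement of cis‑2‑vinylcyclopropanecarbaldehydes that carry a second acceptor on the formyl‑bearing carbon, which gives 2,5‑dihydrooxepines at or near room temperature. Ring B closes by sigmatropic expansion of the three‑membered ring through a six‑atom cyclic array, so it is neither an exo nor an endo cyclisation, and the ring alkene of the enoate can only be Z. No stereocentre is formed, and the ring‑fusion CH (C6 of 12, C5a of 13) keeps its configuration because none of its bonds is broken. The selectivity needed is reaction of the formyl group and not the ring ketone, which the substrate secures because the ketone carbon lies on the endo face, trans to the vinyl group. The equilibrium should lie on the side of 13 through release of cyclopropane strain and formation of a ketone‑conjugated enol ether (vinylogous ester) and a trisubstituted enoate.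

Step 8
Reactants: 13 tert‑butyl (5aS,6R)‑9‑oxo‑6‑(propan‑2‑yl)‑3,5a,6,7,8,9‑hexahydro‑2‑benzoxepine‑4‑carboxylate
Product: 14 tert‑butyl (5aS,6R)‑9a‑bromo‑1‑hydroxy‑9‑oxo‑6‑(propan‑2‑yl)‑1,3,5a,6,7,8,9,9a‑octahydro‑2‑benzoxepine‑4‑carboxylate (epimers at C1/C9a)
Conditions: NBS, THF/H2O (4:1), 0 °C
Reagents that add atoms: N‑bromosuccinimide, O=C1CCC(=O)N1Br; water, O
Why: Bromohydrin formation on the push–pull enol ether (bromination at the α‑carbon C9a, capture of the oxocarbenium ion by water), in which the quaternary bromide blocks enolisation so the lactol should not unravel to a hydroxymethylene ketone; the configurations at C1 and C9a do not matter because both centres are reset.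

Step 9
Reactants: 14 tert‑butyl (5aS,6R)‑9a‑bromo‑1‑hydroxy‑9‑oxo‑6‑(propan‑2‑yl)‑1,3,5a,6,7,8,9,9a‑octahydro‑2‑benzoxepine‑4‑carboxylate
Product: 16 tert‑butyl (5aS,6R,9aS)‑1,9‑dioxo‑6‑(propan‑2‑yl)‑1,3,5a,6,7,8,9,9a‑octahydro‑2‑benzoxepine‑4‑carboxylate, via bromo keto lactone 15 (not isolated)
Conditions: Dess–Martin periodinane, pyridine, CH2Cl2, rt; filtration; then Zn, AcOH/THF, 0 °C
Reagents that add atoms: none
Why: Lactol‑to‑lactone oxidation followed by zinc reduction of the α‑bromo‑β‑dicarbonyl unit through its zinc enolate, after which keto–enol equilibration should leave C9a–H trans to C5a–H with the lactone carbonyl equatorial.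

Step 10
Reactants: 16 tert‑butyl (5aS,6R,9aS)‑1,9‑dioxo‑6‑(propan‑2‑yl)‑1,3,5a,6,7,8,9,9a‑octahydro‑2‑benzoxepine‑4‑carboxylate
Product: 17 tert‑butyl (5aS,6R,9aS)‑9‑methylidene‑1‑oxo‑6‑(propan‑2‑yl)‑1,3,5a,6,7,8,9,9a‑octahydro‑2‑benzoxepine‑4‑carboxylate
Conditions: Zn, CH2Br2, TiCl4, THF (reagent pre‑formed at 0–5 °C); then CH2Cl2, 0 °C → rt
Reagents that add atoms: dibromomethane, BrCBr
Why: Takai–Lombardo methylenation with the non‑basic zinc/titanium gem‑dimetallic reagent, which olefinates readily enolisable ketones beside esters and lactones; it should take the keto tautomer with the equatorial C9a substituent, so C9a is fixed as in the target.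

Step 11
Reactants: 17 tert‑butyl (5aS,6R,9aS)‑9‑methylidene‑1‑oxo‑6‑(propan‑2‑yl)‑1,3,5a,6,7,8,9,9a‑octahydro‑2‑benzoxepine‑4‑carboxylate
Product: 18 tert‑butyl (5aS,6R,9S,9aS)‑9‑hydroxy‑9‑(hydroxymethyl)‑1‑oxo‑6‑(propan‑2‑yl)‑1,3,5a,6,7,8,9,9a‑octahydro‑2‑benzoxepine‑4‑carboxylate
Conditions: OsO4 (2 mol %), NMO, acetone/H2O, 0 °C; crude diol taken on at once
Reagents that add atoms: N‑methylmorpholine N‑oxide, C[N+]1([O-])CCOCC1 (oxygen relayed by catalytic OsO4, O=[Os](=O)(=O)=O); water, O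
Why: Upjohn dihydroxylation, in which OsO4 should select the electron‑rich 1,1‑disubstituted alkene over the enoate and approach from the equatorial direction (away from the axial hydrogens at C5a and C7), giving the equatorial tertiary hydroxyl and the axial CH2OH, i.e. 9S.

Step 12
Reactants: 1 isovaleraldehyde; 2 methyl vinyl ketone
Product: 19 (2S)‑5‑oxo‑2‑(propan‑2‑yl)hexanal
Conditions: (S)‑2‑[methoxy(diphenyl)methyl]pyrrolidine (5 mol %), ethyl 3,4‑dihydroxybenzoate (20 mol %), neat, 4 °C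
Reagents that add atoms: none
Why: The same organocatalytic enamine Michael addition as in step 1, run with the enantiomeric catalyst so that the α‑carbon should be set as S.

Step 13
Reactants: 19 (2S)‑5‑oxo‑2‑(propan‑2‑yl)hexanal
Product: 20 (4S)‑4‑(propan‑2‑yl)cyclohex‑2‑en‑1‑one ((S)‑cryptone)
Conditions: LiOH (cat.), iPrOH, rt
Reagents that add atoms: none
Why: Intramolecular aldol condensation as in step 2, with the stereocentre carried over unchanged.

Step 14
Reactants: 20 (S)‑cryptone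
Product: 22 (3S,4S)‑3‑ethenyl‑4‑(propan‑2‑yl)cyclohex‑1‑en‑1‑yl trifluoromethanesulfonate, via magnesium enolate 21 (not isolated)
Conditions: CH2=CHMgBr, CuBr·SMe2 (10 mol %), THF, −78 °C; then Comins' reagent, −78 °C → rt
Reagents that add atoms: vinylmagnesium bromide, C=C[Mg]Br; N‑(5‑chloropyridin‑2‑yl)‑1,1,1‑trifluoro‑N‑[(trifluoromethyl)sulfonyl]methanesulfonamide (Comins' reagent), FC(F)(F)S(=O)(=O)N(c1ccc(Cl)cn1)S(=O)(=O)C(F)(F)F
Why: Copper‑catalysed conjugate addition of the vinyl Grignard reagent anti to the C4 isopropyl group (trans 3,4‑disubstitution) followed by regiospecific O‑triflation of the enolate so formed.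

Step 15
Reactants: 22 (3S,4S)‑3‑ethenyl‑4‑(propan‑2‑yl)cyclohex‑1‑en‑1‑yl trifluoromethanesulfonate
Product: 23 (3S,4S)‑3‑formyl‑4‑(propan‑2‑yl)cyclohex‑1‑en‑1‑yl trifluoromethanesulfonate
Conditions: OsO4 (2 mol %), NaIO4, 2,6‑lutidine, dioxane/H2O (3:1), rt
Reagents that add atoms: sodium periodate, [Na+].[O-]I(=O)(=O)=O (oxygen relayed by catalytic OsO4, O=[Os](=O)(=O)=O)
Why: Lemieux–Johnson cleavage, in which OsO4 should attack the monosubstituted vinyl group and not the strongly deactivated enol triflate alkene, while the buffered medium keeps the more stable trans arrangement at C3.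

Step 16
Reactants: 23 (3S,4S)‑3‑formyl‑4‑(propan‑2‑yl)cyclohex‑1‑en‑1‑yl trifluoromethanesulfonate; 24 methyl (triphenyl‑λ5‑phosphanylidene)acetate
Product: 26 methyl (2Z)‑2‑bromo‑3‑[(1S,6S)‑6‑(propan‑2‑yl)‑3‑{[(trifluoromethyl)sulfonyl]oxy}cyclohex‑2‑en‑1‑yl]prop‑2‑enoate, via bromo ylide 25 (not isolated)
Conditions: 24, NBS, CH2Cl2, −20 °C; then 23, rt
Reagents that add atoms: N‑bromosuccinimide, O=C1CCC(=O)N1Br
Why: Tandem ylide bromination/Wittig olefination, in which the stabilised α‑bromo ylide should place the ester trans to the aldehyde substituent, so bromine ends cis to the ring (2Z).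

Step 17
Reactants: 26 methyl (2Z)‑2‑bromo‑3‑[(1S,6S)‑6‑(propan‑2‑yl)‑3‑{[(trifluoromethyl)sulfonyl]oxy}cyclohex‑2‑en‑1‑yl]prop‑2‑enoate
Product: 27 methyl (2E)‑2‑(hydroxymethyl)‑3‑[(1S,6S)‑3‑(hydroxymethyl)‑6‑(propan‑2‑yl)cyclohex‑2‑en‑1‑yl]prop‑2‑enoate
Conditions: Bu3SnCH2OH (2.5 equiv), Pd(PPh3)4 (10 mol %), LiCl, 1,4‑dioxane, 95 °C
Reagents that add atoms: (tributylstannyl)methanol, CCCC[Sn](CCCC)(CCCC)CO
Why: Twofold Stille cross‑coupling (Kosugi hydroxymethylation) at the enol triflate and at the α‑bromo enoate, with retention of alkene geometry so that the new CH2OH on Cα stays cis to the ring (2E).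

Step 18
Reactants: 27 methyl (2E)‑2‑(hydroxymethyl)‑3‑[(1S,6S)‑3‑(hydroxymethyl)‑6‑(propan‑2‑yl)cyclohex‑2‑en‑1‑yl]prop‑2‑enoate
Product: 28 methyl (2E)‑2‑({[tert‑butyl(dimethyl)silyl]oxy}methyl)‑3‑[(1S,6S)‑3‑({[tert‑butyl(dimethyl)silyl]oxy}methyl)‑6‑(propan‑2‑yl)cyclohex‑2‑en‑1‑yl]prop‑2‑enoate
Conditions: TBSCl (2.4 equiv), imidazole, DMF, rt
Reagents that add atoms: tert‑butyl(chloro)dimethylsilane, CC(C)(C)[Si](C)(C)Cl
Why: Standard silylation of both primary allylic alcohols so that the acid can later be activated without self‑esterification.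

Step 19
Reactants: 28 methyl (2E)‑2‑({[tert‑butyl(dimethyl)silyl]oxy}methyl)‑3‑[(1S,6S)‑3‑({[tert‑butyl(dimethyl)silyl]oxy}methyl)‑6‑(propan‑2‑yl)cyclohex‑2‑en‑1‑yl]prop‑2‑enoate
Product: 29 (2E)‑2‑({[tert‑butyl(dimethyl)silyl]oxy}methyl)‑3‑[(1S,6S)‑3‑({[tert‑butyl(dimethyl)silyl]oxy}methyl)‑6‑(propan‑2‑yl)cyclohex‑2‑en‑1‑yl]prop‑2‑enoic acid
Conditions: LiOH, THF/MeOH/H2O, 40 °C; then aq. HCl to pH 4, 0 °C
Reagents that add atoms: lithium hydroxide, [Li+].[OH-]
Why: Saponification of the methyl ester, in which aqueous hydroxide should not deprotonate the doubly allylic C1′–H, so alkene geometry and configuration are kept and the primary silyl ethers survive.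

Step 20
Reactants: 18 tert‑butyl (5aS,6R,9S,9aS)‑9‑hydroxy‑9‑(hydroxymethyl)‑1‑oxo‑6‑(propan‑2‑yl)‑1,3,5a,6,7,8,9,9a‑octahydro‑2‑benzoxepine‑4‑carboxylate; 29 (2E)‑2‑({[tert‑butyl(dimethyl)silyl]oxy}methyl)‑3‑[(1S,6S)‑3‑({[tert‑butyl(dimethyl)silyl]oxy}methyl)‑6‑(propan‑2‑yl)cyclohex‑2‑en‑1‑yl]prop‑2‑enoic acid
Product: 30 tert‑butyl (5aS,6R,9S,9aS)‑9‑{[((2E)‑2‑({[tert‑butyl(dimethyl)silyl]oxy}methyl)‑3‑[(1S,6S)‑3‑({[tert‑butyl(dimethyl)silyl]oxy}methyl)‑6‑(propan‑2‑yl)cyclohex‑2‑en‑1‑yl]prop‑2‑enoyl)oxy]methyl}‑9‑hydroxy‑1‑oxo‑6‑(propan‑2‑yl)‑1,3,5a,6,7,8,9,9a‑octahydro‑2‑benzoxepine‑4‑carboxylate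
Conditions: DCC, DMAP (10 mol %), CH2Cl2, 0 °C
Reagents that add atoms: none
Why: Steglich esterification, in which the primary CH2OH should be acylated in preference to the tertiary hydroxyl; the low temperature and immediate use of crude 18 limit attack of the free primary hydroxyl on the lactone carbonyl.

Step 21
Reactants: 30 tert‑butyl (5aS,6R,9S,9aS)‑9‑{[((2E)‑2‑({[tert‑butyl(dimethyl)silyl]oxy}methyl)‑3‑[(1S,6S)‑3‑({[tert‑butyl(dimethyl)silyl]oxy}methyl)‑6‑(propan‑2‑yl)cyclohex‑2‑en‑1‑yl]prop‑2‑enoyl)oxy]methyl}‑9‑hydroxy‑1‑oxo‑6‑(propan‑2‑yl)‑1,3,5a,6,7,8,9,9a‑octahydro‑2‑benzoxepine‑4‑carboxylate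
Product: 31 (5aS,6R,9S,9aS)‑9‑hydroxy‑9‑{[((2E)‑2‑(hydroxymethyl)‑3‑[(1S,6S)‑3‑(hydroxymethyl)‑6‑(propan‑2‑yl)cyclohex‑2‑en‑1‑yl]prop‑2‑enoyl)oxy]methyl}‑1‑oxo‑6‑(propan‑2‑yl)‑1,3,5a,6,7,8,9,9a‑octahydro‑2‑benzoxepine‑4‑carboxylic acid (CNP0361406.8)
Conditions: TFA/CH2Cl2 (1:4), H2O (5 equiv), 0 °C → rt; then MeOH, rt
Reagents that add atoms: none
Why: Acidolysis, in which trifluoroacetic acid should cleave the tert‑butyl ester with loss of isobutene and, with water, the two primary silyl ethers, while the ester link, the lactone and the tertiary alcohol are stable; methanol removes any trifluoroacetate esters formed in passing.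

**Compound list**

1 | isovaleraldehyde (3‑methylbutanal) | CC(C)CC=O | starting material
2 | methyl vinyl ketone | CC(=O)C=C | starting material
3 | (2R)‑5‑oxo‑2‑(propan‑2‑yl)hexanal | CC(C)[C@H](C=O)CCC(C)=O | intermediate
4 | (4R)‑4‑(propan‑2‑yl)cyclohex‑2‑en‑1‑one, (R)‑cryptone | CC(C)[C@H]1CCC(=O)C=C1 | intermediate
5 | formaldehyde | C=O | starting material
6 | (4R)‑2‑(hydroxymethyl)‑4‑(propan‑2‑yl)cyclohex‑2‑en‑1‑one | CC(C)[C@H]1CCC(=O)C(CO)=C1 | intermediate
7 | (4R)‑2‑({[tert‑butyl(dimethyl)silyl]oxy}methyl)‑4‑(propan‑2‑yl)cyclohex‑2‑en‑1‑one | CC(C)[C@H]1CCC(=O)C(CO[Si](C)(C)C(C)(C)C)=C1 | intermediate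
8 | tert‑butyl 2‑(bromomethyl)prop‑2‑enoate | C=C(CBr)C(=O)OC(C)(C)C | starting material
9 | [2‑(tert‑butoxycarbonyl)prop‑2‑en‑1‑yl](dimethyl)sulfonium bromide | C[S+](C)CC(=C)C(=O)OC(C)(C)C.[Br-] | intermediate
10 | tert‑butyl 2‑[(1S,5R,6S,7S)‑1‑({[tert‑butyl(dimethyl)silyl]oxy}methyl)‑2‑oxo‑5‑(propan‑2‑yl)bicyclo[4.1.0]heptan‑7‑yl]prop‑2‑enoate (cyclopropane anti to isopropyl, acrylate exo and cis to CH2OTBS) | CC(C)[C@H]1CCC(=O)[C@]2(CO[Si](C)(C)C(C)(C)C)[C@@H](C(=C)C(=O)OC(C)(C)C)[C@H]12 | intermediate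
11 | tert‑butyl 2‑[(1S,5R,6S,7S)‑1‑(hydroxymethyl)‑2‑oxo‑5‑(propan‑2‑yl)bicyclo[4.1.0]heptan‑7‑yl]prop‑2‑enoate | CC(C)[C@H]1CCC(=O)[C@]2(CO)[C@@H](C(=C)C(=O)OC(C)(C)C)[C@H]12 | intermediate
12 | tert‑butyl 2‑[(1S,5R,6S,7S)‑1‑formyl‑2‑oxo‑5‑(propan‑2‑yl)bicyclo[4.1.0]heptan‑7‑yl]prop‑2‑enoate (formyl cis to the vinyl group) | CC(C)[C@H]1CCC(=O)[C@]2(C=O)[C@@H](C(=C)C(=O)OC(C)(C)C)[C@H]12 | intermediate
13 | tert‑butyl (5aS,6R)‑9‑oxo‑6‑(propan‑2‑yl)‑3,5a,6,7,8,9‑hexahydro‑2‑benzoxepine‑4‑carboxylate | CC(C)[C@H]1CCC(=O)C2=COCC(C(=O)OC(C)(C)C)=C[C@H]12 | intermediate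
14 | tert‑butyl (5aS,6R)‑9a‑bromo‑1‑hydroxy‑9‑oxo‑6‑(propan‑2‑yl)‑1,3,5a,6,7,8,9,9a‑octahydro‑2‑benzoxepine‑4‑carboxylate (epimers at C1/C9a) | CC(C)[C@H]1CCC(=O)C2(Br)C(O)OCC(C(=O)OC(C)(C)C)=C[C@H]12 | intermediate
15 | tert‑butyl (5aS,6R)‑9a‑bromo‑1,9‑dioxo‑6‑(propan‑2‑yl)‑1,3,5a,6,7,8,9,9a‑octahydro‑2‑benzoxepine‑4‑carboxylate (epimers at C9a) | CC(C)[C@H]1CCC(=O)C2(Br)C(=O)OCC(C(=O)OC(C)(C)C)=C[C@H]12 | intermediate
16 | tert‑butyl (5aS,6R,9aS)‑1,9‑dioxo‑6‑(propan‑2‑yl)‑1,3,5a,6,7,8,9,9a‑octahydro‑2‑benzoxepine‑4‑carboxylate (keto form, trans‑fused) | CC(C)[C@H]1CCC(=O)[C@H]2C(=O)OCC(C(=O)OC(C)(C)C)=C[C@H]12 | intermediate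
17 | tert‑butyl (5aS,6R,9aS)‑9‑methylidene‑1‑oxo‑6‑(propan‑2‑yl)‑1,3,5a,6,7,8,9,9a‑octahydro‑2‑benzoxepine‑4‑carboxylate | CC(C)[C@H]1CCC(=C)[C@H]2C(=O)OCC(C(=O)OC(C)(C)C)=C[C@H]12 | intermediate
18 | tert‑butyl (5aS,6R,9S,9aS)‑9‑hydroxy‑9‑(hydroxymethyl)‑1‑oxo‑6‑(propan‑2‑yl)‑1,3,5a,6,7,8,9,9a‑octahydro‑2‑benzoxepine‑4‑carboxylate | CC(C)[C@H]1CC[C@@](O)(CO)[C@H]2C(=O)OCC(C(=O)OC(C)(C)C)=C[C@H]12 | intermediate
19 | (2S)‑5‑oxo‑2‑(propan‑2‑yl)hexanal | CC(C)[C@@H](C=O)CCC(C)=O | intermediate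
20 | (4S)‑4‑(propan‑2‑yl)cyclohex‑2‑en‑1‑one, (S)‑cryptone | CC(C)[C@@H]1CCC(=O)C=C1 | intermediate
21 | bromomagnesium (3S,4S)‑3‑ethenyl‑4‑(propan‑2‑yl)cyclohex‑1‑en‑1‑olate | C=C[C@@H]1C=C(O[Mg]Br)CC[C@H]1C(C)C | intermediate
22 | (3S,4S)‑3‑ethenyl‑4‑(propan‑2‑yl)cyclohex‑1‑en‑1‑yl trifluoromethanesulfonate (vinyl trans to isopropyl) | C=C[C@@H]1C=C(OS(=O)(=O)C(F)(F)F)CC[C@H]1C(C)C | intermediate
23 | (3S,4S)‑3‑formyl‑4‑(propan‑2‑yl)cyclohex‑1‑en‑1‑yl trifluoromethanesulfonate | O=C[C@@H]1C=C(OS(=O)(=O)C(F)(F)F)CC[C@H]1C(C)C | intermediate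
24 | methyl (triphenyl‑λ5‑phosphanylidene)acetate | COC(=O)C=P(c1ccccc1)(c1ccccc1)c1ccccc1 | starting material
25 | methyl bromo(triphenyl‑λ5‑phosphanylidene)acetate | COC(=O)C(Br)=P(c1ccccc1)(c1ccccc1)c1ccccc1 | intermediate
26 | methyl (2Z)‑2‑bromo‑3‑[(1S,6S)‑6‑(propan‑2‑yl)‑3‑{[(trifluoromethyl)sulfonyl]oxy}cyclohex‑2‑en‑1‑yl]prop‑2‑enoate | COC(=O)/C(Br)=C/[C@@H]1C=C(OS(=O)(=O)C(F)(F)F)CC[C@H]1C(C)C | intermediate
27 | methyl (2E)‑2‑(hydroxymethyl)‑3‑[(1S,6S)‑3‑(hydroxymethyl)‑6‑(propan‑2‑yl)cyclohex‑2‑en‑1‑yl]prop‑2‑enoate | COC(=O)/C(CO)=C/[C@@H]1C=C(CO)CC[C@H]1C(C)C | intermediate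
28 | methyl (2E)‑2‑({[tert‑butyl(dimethyl)silyl]oxy}methyl)‑3‑[(1S,6S)‑3‑({[tert‑butyl(dimethyl)silyl]oxy}methyl)‑6‑(propan‑2‑yl)cyclohex‑2‑en‑1‑yl]prop‑2‑enoate | COC(=O)/C(CO[Si](C)(C)C(C)(C)C)=C/[C@@H]1C=C(CO[Si](C)(C)C(C)(C)C)CC[C@H]1C(C)C | intermediate
29 | (2E)‑2‑({[tert‑butyl(dimethyl)silyl]oxy}methyl)‑3‑[(1S,6S)‑3‑({[tert‑butyl(dimethyl)silyl]oxy}methyl)‑6‑(propan‑2‑yl)cyclohex‑2‑en‑1‑yl]prop‑2‑enoic acid | OC(=O)/C(CO[Si](C)(C)C(C)(C)C)=C/[C@@H]1C=C(CO[Si](C)(C)C(C)(C)C)CC[C@H]1C(C)C | intermediate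
30 | bis‑TBS ether tert‑butyl ester of the target (name as in step 20) | CC(C)[C@H]1CC[C@@](O)(COC(=O)/C(=C/[C@@H]2C=C(CO[Si](C)(C)C(C)(C)C)CC[C@H]2C(C)C)CO[Si](C)(C)C(C)(C)C)[C@H]2C(=O)OCC(C(=O)OC(C)(C)C)=C[C@H]12 | intermediate
31 | CNP0361406.8 (name as in step 21) | CC(C)[C@H]1CC[C@@](O)(COC(=O)/C(=C/[C@@H]2C=C(CO)CC[C@H]2C(C)C)CO)[C@H]2C(=O)OCC(C(=O)O)=C[C@H]12 | target

**Count and risks**

Total step count: 21. Longest linear sequence: 13 steps (steps 1–11, 20, 21); the acyl half is an eight‑step branch (steps 12–19).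

Step 5. The conjugate addition of the allylic sulfonium ylide to the α‑substituted, γ‑branched enone may be too slow, so that [2,3]‑rearrangement of the ylide or consumption of the sulfonium salt by carbonate takes over. The fallback sets out from 7 and 8 and returns at 10. Bromide 8 is treated with PhSO2Na (DMF, rt) to give tert‑butyl 2‑[(phenylsulfonyl)methyl]prop‑2‑enoate F1. Deprotonation of F1 with KOtBu (THF/DMF, −40 °C) gives a sulfonyl‑stabilised allyl anion, a stronger nucleophile than the ylide. Its Michael addition to 7 anti to the isopropyl group gives the potassium enolate of the sulfonyl Michael adduct F2. That enolate closes by 1,3‑elimination of benzenesulfinate (the Julia–Martel vinylcyclopropane synthesis) to 10, where the route resumes.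

Step 10. Enolisation and titanium chelation of the β‑keto lactone may stop the olefination, or the new alkene may drift into conjugation with the lactone. The fallback sets out from 15, isolated after the oxidation of step 9 and before the zinc treatment, and returns at 17. The ketone of 15, which cannot enolise toward C9a, is methylenated with the Tebbe reagent Cp2Ti(μ‑Cl)(μ‑CH2)AlMe2 (pyridine, THF/PhMe, −40 → 0 °C) to give tert‑butyl (5aS,6R)‑9a‑bromo‑9‑methylidene‑1‑oxo‑6‑(propan‑2‑yl)‑1,3,5a,6,7,8,9,9a‑octahydro‑2‑benzoxepine‑4‑carboxylate F4. Zinc in AcOH/THF at 0 °C then removes the bromine through the zinc dienolate, whose α‑protonation should give 17.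

Step 8. Ring–chain tautomerism of the bromo lactol in the aqueous medium may be followed by hydrolytic loss of the formyl carbon (retro‑Claisen deformylation), or the enol ether may open before it is brominated. The fallback sets out from 13 and returns at 15, avoiding any free lactol. Treatment of 13 with NBS in MeOH/CH2Cl2 at 0 °C gives the closed acetal tert‑butyl (5aS,6R)‑9a‑bromo‑1‑methoxy‑9‑oxo‑6‑(propan‑2‑yl)‑1,3,5a,6,7,8,9,9a‑octahydro‑2‑benzoxepine‑4‑carboxylate F3. Grieco oxidation of the cyclic acetal (mCPBA, BF3·OEt2 cat., CH2Cl2, 0 °C) then gives the bromo keto lactone 15, which enters step 9 at the zinc reduction.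

**Further compounds**

F1 | step 5 | tert‑butyl 2‑[(phenylsulfonyl)methyl]prop‑2‑enoate | C=C(CS(=O)(=O)c1ccccc1)C(=O)OC(C)(C)C
F2 | step 5 | potassium (4R)‑3‑[2‑(tert‑butoxycarbonyl)‑1‑(phenylsulfonyl)prop‑2‑en‑1‑yl]‑2‑({[tert‑butyl(dimethyl)silyl]oxy}methyl)‑4‑(propan‑2‑yl)cyclohex‑1‑en‑1‑olate (new bond at C3 trans to isopropyl) | CC(C)[C@H]1CCC([O-])=C(CO[Si](C)(C)C(C)(C)C)[C@@H]1C(C(=C)C(=O)OC(C)(C)C)S(=O)(=O)c1ccccc1.[K+]
F3 | step 8 | tert‑butyl (5aS,6R)‑9a‑bromo‑1‑methoxy‑9‑oxo‑6‑(propan‑2‑yl)‑1,3,5a,6,7,8,9,9a‑octahydro‑2‑benzoxepine‑4‑carboxylate | CC(C)[C@H]1CCC(=O)C2(Br)C(OC)OCC(C(=O)OC(C)(C)C)=C[C@H]12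
F4 | step 10 | tert‑butyl (5aS,6R)‑9a‑bromo‑9‑methylidene‑1‑oxo‑6‑(propan‑2‑yl)‑1,3,5a,6,7,8,9,9a‑octahydro‑2‑benzoxepine‑4‑carboxylate | CC(C)[C@H]1CCC(=C)C2(Br)C(=O)OCC(C(=O)OC(C)(C)C)=C[C@H]12
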